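**Retrosynthetic overview**

- Ring labels: A = terminal 2,4-dihydroxyphenyl ketone ring; B = central 1,4-phenylene; C = central 2,4-dihydroxy-5-aryloxyphenyl ketone ring; D = 4-hydroxyphenyl.
- Target ⇒ ring C salicylaldehyde + 4-ethynylphenol. The C(=O)–Cα bond of the ring C/ring D enone is made last; the formyl carbon acts as an acyl anion equivalent (chelation-assisted acyl-rhodium hydride) and adds across the terminal alkyne.
- That aldehyde ⇒ ring B/ring C dialdehyde + 2,4-dihydroxyacetophenone by Claisen–Schmidt at the ring B formyl only. The two formyl groups are used with opposite polarity: ring B as electrophile, ring C as acyl nucleophile.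
- Dialdehyde ⇒ bis-O-demethylation ⇐ Vilsmeier formylation of ring C ⇐ SNAr diaryl ether from 2,4-dimethoxyphenol + 4-fluorobenzaldehyde.
- Rings: none is formed; all four benzene rings are bought. B and C are joined first, A is attached next, D last.

Assumption: the target has no stereocentre, so "single enantiomer" is read as the single (E,E) geometric isomer.

**Step 1**
Reactants: 1 2,4-dimethoxyphenol; 2 4-fluorobenzaldehyde
Product: 3 4-(2,4-dimethoxyphenoxy)benzaldehyde
Conditions: K2CO3 (1.5 equiv), DMF, 120 °C, N2
Reagents that add atoms: none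
Why: Nucleophilic aromatic substitution (SNAr): the electron-rich phenoxide adds para to the formyl group of 2 and fluoride leaves from the Meisenheimer adduct; no stereocentre is involved.

**Step 2**
Reactants: 3 4-(2,4-dimethoxyphenoxy)benzaldehyde
Product: 5 5-(4-formylphenoxy)-2,4-dimethoxybenzaldehyde, via aryl iminium chloride 4 (not isolated)
Conditions: POCl3 (1.5 equiv), DMF, 0 → 70 °C; then ice–water
Reagents that add atoms: N,N-dimethylformamide CN(C)C=O; water O
Why: Vilsmeier–Haack formylation: the chloroiminium ion attacks only ring C, para to one methoxy and ortho to the other (the site at which 1,2,4-trimethoxybenzene is formylated), while formyl-deactivated ring B and its aldehyde are inert; no stereocentre is involved.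

**Step 3**
Reactants: 5 5-(4-formylphenoxy)-2,4-dimethoxybenzaldehyde
Product: 7 5-(4-formylphenoxy)-2,4-dihydroxybenzaldehyde, via bis(dibromoboryl) ether 6 (not isolated)
Conditions: BBr3 (5 equiv), CH2Cl2, −78 °C → rt; then H2O
Reagents that add atoms: none
Why: Lewis-acid ether cleavage: BBr3 coordinates each methoxy oxygen and bromide removes the methyl group by SN2, whereas the diaryl ether and the two reversibly complexed aldehydes survive; no stereocentre is involved.

**Step 4**
Reactants: 7 5-(4-formylphenoxy)-2,4-dihydroxybenzaldehyde; 8 1-(2,4-dihydroxyphenyl)ethanone (2,4-dihydroxyacetophenone)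
Product: 10 5-{4-[(1E)-3-(2,4-dihydroxyphenyl)-3-oxoprop-1-en-1-yl]phenoxy}-2,4-dihydroxybenzaldehyde, via racemic aldol adduct 9 (not isolated)
Conditions: 8 (1.0 equiv), KOH (50% aq, excess), EtOH, rt, 48 h, Ar; then 2 M HCl
Reagents that add atoms: none
Why: Claisen–Schmidt condensation (crossed aldol, E1cB dehydration): under KOH the ring C formyl sits on a phenoxide dianion and is a deactivated vinylogous carboxylate, so the enolate of 8 adds only to the ring B formyl, and loss of water from the transient racemic aldol 9 gives the thermodynamically favoured (E)-alkene; no stereocentre remains.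

**Step 5**
Reactants: 10 5-{4-[(1E)-3-(2,4-dihydroxyphenyl)-3-oxoprop-1-en-1-yl]phenoxy}-2,4-dihydroxybenzaldehyde; 11 4-ethynylphenol
Product: 12 (2E)-1-(2,4-dihydroxyphenyl)-3-[4-({2,4-dihydroxy-5-[(2E)-3-(4-hydroxyphenyl)prop-2-enoyl]phenyl}oxy)phenyl]prop-2-en-1-one (target)
Conditions: [RhCl(cod)]2 (cod = 1,5-cyclooctadiene, 2.5 mol%), dppf (1,1'-bis(diphenylphosphino)ferrocene, Fe(C5H4PPh2)2, 5 mol%), Na2CO3 (20 mol%), 11 (1.5 equiv, slow addition), 1,4-dioxane, 100 °C, Ar
Reagents that add atoms: none
Why: Chelation-assisted rhodium-catalysed intermolecular alkyne hydroacylation: the ortho-phenoxide binds monovalent rhodium and directs oxidative addition of the formyl C–H to an acyl hydride of trivalent rhodium that serves as an acyl anion equivalent, syn hydrometalation places rhodium on the terminal alkyne carbon and C–C reductive elimination delivers the linear enone whose (E) geometry follows from the syn addition of H and acyl; the 2'-hydroxychalcone already present is the product class of this reaction and is tolerated, and no stereocentre is formed.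

**Compound list**

1 | 2,4-dimethoxyphenol | COc1ccc(O)c(OC)c1 | starting material
2 | 4-fluorobenzaldehyde | O=Cc1ccc(F)cc1 | starting material
3 | 4-(2,4-dimethoxyphenoxy)benzaldehyde | COc1ccc(Oc2ccc(C=O)cc2)c(OC)c1 | intermediate
4 | N-{[5-(4-formylphenoxy)-2,4-dimethoxyphenyl]methylidene}-N-methylmethanaminium chloride (aryl iminium chloride, not isolated) | COc1cc(OC)c(C=[N+](C)C)cc1Oc1ccc(C=O)cc1.[Cl-] | intermediate
5 | 5-(4-formylphenoxy)-2,4-dimethoxybenzaldehyde | COc1cc(OC)c(C=O)cc1Oc1ccc(C=O)cc1 | intermediate
6 | 2,4-bis(dibromoboryloxy)-5-(4-formylphenoxy)benzaldehyde (bis(dibromoboryl) ether, not isolated) | O=Cc1ccc(Oc2cc(C=O)c(OB(Br)Br)cc2OB(Br)Br)cc1 | intermediate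
7 | 5-(4-formylphenoxy)-2,4-dihydroxybenzaldehyde | O=Cc1ccc(Oc2cc(C=O)c(O)cc2O)cc1 | intermediate
8 | 1-(2,4-dihydroxyphenyl)ethanone | CC(=O)c1ccc(O)cc1O | starting material
9 | racemic 5-{4-[3-(2,4-dihydroxyphenyl)-1-hydroxy-3-oxopropyl]phenoxy}-2,4-dihydroxybenzaldehyde (aldol adduct, not isolated) | O=Cc1cc(Oc2ccc(C(O)CC(=O)c3ccc(O)cc3O)cc2)c(O)cc1O | intermediate
10 | 5-{4-[(1E)-3-(2,4-dihydroxyphenyl)-3-oxoprop-1-en-1-yl]phenoxy}-2,4-dihydroxybenzaldehyde | O=Cc1cc(Oc2ccc(/C=C/C(=O)c3ccc(O)cc3O)cc2)c(O)cc1O | intermediate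
11 | 4-ethynylphenol | C#Cc1ccc(O)cc1 | starting material
12 | (2E)-1-(2,4-dihydroxyphenyl)-3-[4-({2,4-dihydroxy-5-[(2E)-3-(4-hydroxyphenyl)prop-2-enoyl]phenyl}oxy)phenyl]prop-2-en-1-one | O=C(/C=C/c1ccc(Oc2cc(C(=O)/C=C/c3ccc(O)cc3)c(O)cc2O)cc1)c1ccc(O)cc1O | target

**Totals**

Total step count: 5. Longest linear sequence: 5 steps (1 → 3 → 5 → 7 → 10 → 12).

**Steps most likely to fail, with fallbacks**

Step 5 is the main risk. The hydroacylation of a terminal aryl alkyne may give some branched 2-aryl enone beside the linear chalcone; which isomer dominates with this catalyst is not secured by precedent I can point to. The alkyne may also oligomerise, the new 2'-hydroxychalcone may close to a flavanone, and the polyphenol may bind the catalyst. The fallback gives up the hydroacylation and makes the ring C ketone by Friedel–Crafts acylation. It sets out from 3, which is acylated on ring C with (E)-3-(4-methoxyphenyl)prop-2-enoyl chloride (SnCl4, CH2Cl2, 0 °C; same ring position as the Vilsmeier formylation) to give (E)-4-{2,4-dimethoxy-5-[3-(4-methoxyphenyl)prop-2-enoyl]phenoxy}benzaldehyde F1. Its single aldehyde is condensed with 8 (KOH, EtOH/H2O, rt) to give (2E)-1-(2,4-dihydroxyphenyl)-3-[4-({2,4-dimethoxy-5-[(2E)-3-(4-methoxyphenyl)prop-2-enoyl]phenyl}oxy)phenyl]prop-2-en-1-one F2. The three methyl ethers are then cleaved with BBr3 (CH2Cl2, −78 → 0 °C; then H2O), which comes back to the route at 12.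

Step 4 is the second risk. The polyphenoxide of 8 enolises poorly, the ring B aldehyde can undergo Cannizzaro reaction in concentrated KOH, and the ring C aldehyde may react slowly. The fallback replaces the aldol by a Wittig olefination under near-neutral conditions. Commercial 2-chloro-1-(2,4-dihydroxyphenyl)ethanone and PPh3 (toluene, 80 °C) give [2-(2,4-dihydroxyphenyl)-2-oxoethyl]triphenylphosphonium chloride F3. One equivalent of aqueous NaOH converts it to the stabilised ylide 1-(2,4-dihydroxyphenyl)-2-(triphenyl-λ5-phosphanylidene)ethanone F4. The fallback sets out from 7, which is heated with F4 (THF, reflux). The ylide reacts with the more electrophilic ring B aldehyde, gives the (E)-enone as expected for a stabilised ylide, and comes back to the route at 10.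

Step 3 is the third risk. The para methyl ether may be cleaved incompletely, or the dialdehyde may degrade under BBr3. The fallback reverses the order of deprotection and formylation, so the ether cleavage is done with a protic acid on the robust monoaldehyde. It sets out from 3, which is demethylated (48% HBr, AcOH, reflux) to 4-(2,4-dihydroxyphenoxy)benzaldehyde F5. The free resorcinol ring is then formylated para to one hydroxyl and ortho to the other (POCl3, DMF, MeCN, 0 °C → rt; then H2O), which comes back to the route at 7.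

**Further compounds**

F1 | step 5 | (E)-4-{2,4-dimethoxy-5-[3-(4-methoxyphenyl)prop-2-enoyl]phenoxy}benzaldehyde | COc1ccc(/C=C/C(=O)c2cc(Oc3ccc(C=O)cc3)c(OC)cc2OC)cc1
F2 | step 5 | (2E)-1-(2,4-dihydroxyphenyl)-3-[4-({2,4-dimethoxy-5-[(2E)-3-(4-methoxyphenyl)prop-2-enoyl]phenyl}oxy)phenyl]prop-2-en-1-one | COc1ccc(/C=C/C(=O)c2cc(Oc3ccc(/C=C/C(=O)c4ccc(O)cc4O)cc3)c(OC)cc2OC)cc1
F3 | step 4 | [2-(2,4-dihydroxyphenyl)-2-oxoethyl]triphenylphosphonium chloride | O=C(C[P+](c1ccccc1)(c1ccccc1)c1ccccc1)c1ccc(O)cc1O.[Cl-]
F4 | step 4 | 1-(2,4-dihydroxyphenyl)-2-(triphenyl-λ5-phosphanylidene)ethanone | O=C(C=P(c1ccccc1)(c1ccccc1)c1ccccc1)c1ccc(O)cc1O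
F5 | step 3 | 4-(2,4-dihydroxyphenoxy)benzaldehyde | O=Cc1ccc(Oc2ccc(O)cc2O)cc1
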